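**Retrosynthetic overview**
1. 9 ⇒ 8: the last step removes two O-benzyl groups by hydrogenolysis, which leaves the 8-acetate in place.
2. 8 ⇒ 5: the key disconnection is the C8–O bond. The whole acetoxy group is placed on C8–H, para to the 5-OH, so the 8-oxygen never has to be distinguished from the other OH groups.
3. 5 ⇒ 2 ⇒ 1: the O-pattern (7-OMe, 3- and 4'-OBn, free 5-OH) is written onto kaempferol through its tetraacetate by ordered deacetylative alkylation.
4. Ring order: no ring is formed. Rings A, C and B come intact from kaempferol.

Assumption: the target SMILES contains no stereocentre or stereogenic axis, so the compound is achiral and no stereocontrol is needed. The only sp3 centre on the way (C8 of transient 7) is erased on tautomerisation.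

**Step 1**
Reactants: 1 kaempferol
Product: 2 kaempferol 3,5,7,4'-tetraacetate
Conditions: Ac2O (6 equiv), pyridine, DMAP (5 mol %), rt, 12 h; pour into ice water, filter
Reagents that add atoms: acetic anhydride, CC(=O)OC(C)=O
Why: Exhaustive O-acetylation under nucleophilic catalysis (pyridine/DMAP) with excess anhydride also takes the chelated 5-OH and gives a crystalline tetraester.

**Step 2**
Reactants: 2 kaempferol 3,5,7,4'-tetraacetate
Product: 5 rhamnocitrin 3,4'-dibenzyl ether, via rhamnocitrin triacetate 3 (not isolated), via rhamnocitrin 4 (not isolated)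
Conditions: MeI (1.3 equiv), K2CO3, acetone (0.5% H2O), 45 °C, 24 h; evaporate; K2CO3, degassed MeOH–DMF, Ar, rt, 1 h; strip MeOH; BnBr (2.2 equiv), 40 °C, 6 h
Reagents that add atoms: methyl iodide, CI; benzyl bromide, BrCc1ccccc1
Why: In this Jurd-type deacetylative alkylation the 7-acetate (ester of the most acidic phenol) is cleaved first and its phenoxide is methylated at once, carbonate-catalysed methanolysis then frees the other three OH groups, and Williamson benzylation takes the 4'- and 3-oxygens but not the 5-OH, which is hydrogen-bonded to C4=O.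

**Step 3**
Reactants: 5 rhamnocitrin 3,4'-dibenzyl ether
Product: 8 pollenitin 8-acetate 3,4'-dibenzyl ether, via potassium 5-phenolate 6 (not isolated), via C8-acetoxy dienone 7 (not isolated)
Conditions: KOt-Bu (1.0 equiv), DMF, −20 °C; then Bu4N[AcO–OSO3] (1.2 equiv, ≤0.2 M, made beforehand from Bu4NHSO5, Ac2O and K2CO3 powder in MeCN at −20 °C, filtered cold, never concentrated), −20 → 0 °C, Ar, dark; aq NaH2PO4/Na2S2O3
Reagents that add atoms: tetrabutylammonium peroxymonosulfate, CCCC[N+](CCCC)(CCCC)CCCC.OOS(=O)(=O)[O-]; acetic anhydride, CC(=O)OC(C)=O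
Why: Proposed new method: an "acetoxy-Elbs" oxidation with the new reagent acetyl peroxysulfate, in which the soft para carbon C8 of phenolate 6 attacks the acetyl-bearing peroxide oxygen of AcO–OSO3− (SN2 at oxygen), sulfate (pKa of HSO4− about 2 against 4.8 for AcOH, departure helped by K+ pairing) leaves, and dienone 7 (racemic at C8, transient) tautomerises to aromatic 8; C8 is expected because it is para to the phenolate, as in the persulfate oxidation of 5-hydroxyflavones, O-acetylation of the hindered chelated 5-O− should be slow because it would expel the poor leaving group SO5(2−) (pKa of HSO5− about 9.4), the neutral benzyl ethers and the C2=C3 bond are far weaker nucleophiles than the phenolate, and the acetyl cap blocks over-oxidation to the 5,8-quinone; the closest known reaction types are the Elbs persulfate oxidation and the α-acyloxylation of enolates with diacyl peroxides.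

**Step 4**
Reactants: 8 pollenitin 8-acetate 3,4'-dibenzyl ether
Product: 9 pollenitin 8-acetate
Conditions: H2 (1 atm), 10% Pd/C, EtOAc–THF 1:1, rt, 4 h; filter, crystallise
Reagents that add atoms: none
Why: Catalytic hydrogenolysis of the two O-benzyl groups in a neutral, non-nucleophilic solvent leaves the aryl acetate, the methyl ether and the tetrasubstituted C2=C3 bond untouched, and with no free OH next to the 8-acetate there is no acyl migration.

**Compound list**
1 | kaempferol (3,5,7-trihydroxy-2-(4-hydroxyphenyl)chromen-4-one) | O=c1c(O)c(-c2ccc(O)cc2)oc2cc(O)cc(O)c12 | starting material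
2 | kaempferol 3,5,7,4'-tetraacetate | CC(=O)Oc1cc(OC(C)=O)c2c(=O)c(OC(C)=O)c(-c3ccc(OC(C)=O)cc3)oc2c1 | intermediate
3 | rhamnocitrin triacetate (3,5,4'-tri-O-acetyl-7-O-methylkaempferol) | COc1cc(OC(C)=O)c2c(=O)c(OC(C)=O)c(-c3ccc(OC(C)=O)cc3)oc2c1 | intermediate
4 | rhamnocitrin (7-O-methylkaempferol, present as its potassium salt) | COc1cc(O)c2c(=O)c(O)c(-c3ccc(O)cc3)oc2c1 | intermediate
5 | rhamnocitrin 3,4'-dibenzyl ether (3-benzyloxy-2-(4-benzyloxyphenyl)-5-hydroxy-7-methoxychromen-4-one) | COc1cc(O)c2c(=O)c(OCc3ccccc3)c(-c3ccc(OCc4ccccc4)cc3)oc2c1 | intermediate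
6 | potassium 5-phenolate of 5 | COc1cc([O-])c2c(=O)c(OCc3ccccc3)c(-c3ccc(OCc4ccccc4)cc3)oc2c1.[K+] | intermediate
7 | C8-acetoxy dienone (8-acetoxy-8H-chromene-4,5-dione tautomer of 8, racemic at C8) | COC1=CC(=O)C2=C(OC(c3ccc(OCc4ccccc4)cc3)=C(OCc3ccccc3)C2=O)C1OC(C)=O | intermediate
8 | pollenitin 8-acetate 3,4'-dibenzyl ether (8-acetoxy-3-benzyloxy-2-(4-benzyloxyphenyl)-5-hydroxy-7-methoxychromen-4-one) | COc1cc(O)c2c(=O)c(OCc3ccccc3)c(-c3ccc(OCc4ccccc4)cc3)oc2c1OC(C)=O | intermediate
9 | pollenitin 8-acetate (8-acetoxy-3,5,4'-trihydroxy-7-methoxyflavone, achiral) | COc1cc(O)c2c(=O)c(O)c(-c3ccc(O)cc3)oc2c1OC(C)=O | target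

**Total step count:** 4. **Longest linear sequence:** 4 (1 → 2 → 5 → 8 → 9).

**Three steps most likely to fail**

Step 3 (the new step).
- Risks: acetyl transfer to O5 instead of oxygen transfer to carbon; transfer of the sulfate end of the peroxide; some attack at C6; stalling near half conversion, because product 8 takes the proton-free site from 6 (unreacted 5 is then recycled).
- Regiochemistry check: the H-6 singlet should be retained and should show an HMBC contact to the chelated 5-OH.
- Fallback (known chemistry) sets out from 5. Classical Elbs persulfate oxidation (K2S2O8, aq KOH–pyridine, rt) gives potassium 3,4'-dibenzyloxy-5-hydroxy-7-methoxyflavon-8-yl sulfate F2. Acid hydrolysis (2 M HCl, Na2SO3, 80 °C, Ar) gives pollenitin 3,4'-dibenzyl ether F3. Its non-chelated 8-OH is acetylated selectively over the hydrogen-bonded 5-OH (Ac2O 1.05 equiv, pyridine, 0 °C), and the route is rejoined at 8.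

Step 2.
- Risks: the order of acetate cleavage must hold in one pot. Too much methylation gives the 7,4'-dimethyl ether, too little gives 7-O-benzyl material, and free flavonol 4 is air-sensitive in base.
- Fallback sets out from 2 and separates the selectivity-determining event from the alkylation. Thiolate-mediated chemoselective 7-deacetylation (PhSH, imidazole, NMP, 0 °C) gives kaempferol 3,5,4'-triacetate F1, which is isolated and crystallised. Base-free Mitsunobu methylation of its single free OH (MeOH, PPh3, DIAD, THF) gives 3. This is now isolated pure, and the route is rejoined at 3 with methanolysis and benzylation as described.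

Step 4.
- Risks: partial saturation of C2=C3, slow cleavage because the product is poorly soluble, or loss of the acetate if a protic solvent is needed.
- Fallback sets out from 8 and replaces hydrogenolysis by Lewis-acid debenzylation with a cation scavenger (BCl3, pentamethylbenzene, CH2Cl2, −78 °C; aryl esters and non-chelated aryl methyl ethers survive). It arrives directly at 9 and makes no new compound (F0).

**Further compounds**
F1 | step 2 | kaempferol 3,5,4'-triacetate (7-OH free) | Oc1cc(OC(C)=O)c2c(=O)c(OC(C)=O)c(-c3ccc(OC(C)=O)cc3)oc2c1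
F2 | step 3 | potassium 3,4'-dibenzyloxy-5-hydroxy-7-methoxyflavon-8-yl sulfate | COc1cc(O)c2c(=O)c(OCc3ccccc3)c(-c3ccc(OCc4ccccc4)cc3)oc2c1OS(=O)(=O)[O-].[K+]
F3 | step 3 | pollenitin 3,4'-dibenzyl ether (5,8-dihydroxy) | COc1cc(O)c2c(=O)c(OCc3ccccc3)c(-c3ccc(OCc4ccccc4)cc3)oc2c1O
F0 | step 4 | none | none
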